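Your hunch that target simply sits at equilibrium with dissolved substrate cannot hold in this flask, because with the solution saturated the side step removes target at about half the rate of the way back.

    solid substrate ⇌ dissolved substrate, rate k1*(cs1 - [dissolved substrate]) while solid is left; crystals form when [dissolved substrate] > cs1 (cs1 = 11 mM, k1 = 0.11 /s)
    dissolved substrate + partner ⇌ target (K2 = 10 /M, k2 = 0.39 /M/s)
    dissolved substrate + target → side product (k3 = 1.6 /M/s)
    2 solid substrate → homo dimer (k4 = 0.12 /M/s)

solid substrate 0.064 M; partner 0.0608 M; time 5.0 min

- a species is counted by the solid substrate in it: one side product or homo dimer counts as two
- a doubled species enters its step squared and goes two at a time
- given per volume of solution although it is solid: solid substrate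
- at the start none of the solid substrate is in solution
- run time (flask): 5.0 min

* amount of target at 5.0 min, in percent of the solid substrate charged
* the change that raises the amount of target at 5.0 min, in percent of the solid substrate charged most ("none" if none brings more than 2 percentage points) (larch / ash / oak / none)
* amount of target at 5.0 min, in percent of the solid substrate charged, after ash

Dividing the rate that makes target by the rate that removes it cancels time. I call the result the holding ratio, the target per dissolved substrate when making and removal match; it is the steady-state approximation for target.

holding ratio = forward coefficient × [partner] ÷ (backward coefficient + side coefficient × [dissolved substrate])

With partner as charged and dissolved substrate at its solubility, the ratio is 0.419, which gives target as 7.20% of the charge under those two conditions; I use that figure as an upper mark, not as a level I expect in this flask.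

The half-life of solid substrate by the dimer step alone, 1.09 min, is shorter than half the run, and dissolving draws on the solid too. I therefore allow the solid half the run. After that, the pool of dissolved substrate plus target, starting at 15.6 mM, falls by the side step:

inverse pool at end = inverse pool at start + 2 × side coefficient × target's share × dissolved substrate's share × time left

This gives 2.81%. Doubling partner gives 4.23%, and doubling solubility, with its ratio of 0.320, gives 3.09%. Both gains stay under 2 percentage points, so I say none. The dissolution coefficient does not enter my reckoning, so ash stays at 2.81%.

The forecast gives 2.8% (2.2% to 3.5%), none for the best change, and 2.7% after ash (2.1% to 3.5%), slightly below my unchanged figure; its ground is that the pool will “drain through the second-order side reaction to a level that barely depends on where they started”.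

The flask gives 3.60% of target, 3.47% after ash, and none for the best change, oak bringing 0.67 points. At 5.00 min the flask holds 8.98% dissolved substrate, so target per dissolved substrate reads 0.400, against my 0.419 and against 0.360 with that moment's amounts. In the neighbouring flask charged with 0.016 M of solid substrate, its amounts put the ratio at 0.486, and its 8.28% target over 16.0% dissolved substrate reads 0.517.

Its constants stand for no real mixture; the flask was simulated.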